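Its constants belong to no real substance; the rest is arithmetic.

Whether to charge 1.00 equiv of free base instead of 0.500 equiv is the decision at hand.

    nucleophile + acid set free ⇌ protonated nucleophile, settled at all times (K1 = 11000 M⁻¹)
    acid set free → by-product carried off (k2 = 0.0014 s⁻¹)
    2 nucleophile → homo dimer (k3 = 9.2 × 10⁻⁴ M⁻¹ s⁻¹)
    solid nucleophile ⇌ nucleophile, rate k4*(cs4 - [nucleophile]) while solid is left; crystals form when [nucleophile] > cs4 (cs4 = 0.063 M, k4 = 7.4 × 10⁻⁴ s⁻¹)
    acid set free + free base ⇌ salt of the base, settled at all times (K5 = 5500 M⁻¹)
    electrophile + nucleophile → acid set free + product (k6 = 9.7 × 10⁻⁴ M⁻¹ s⁻¹)

- maple: electrophile 0.22 M; free base 0.500 equiv; solid nucleophile 1.10 equiv; time 80 min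
- elm: electrophile 0.22 M; free base 1.00 equiv; solid nucleophile 1.10 equiv; time 80 min

1. part of the electrophile that has reacted at the end, maple
2. part of the electrophile that has reacted at the end, elm
3. what raising the equivalents of free base from its lowest to its highest value here does to the part of the electrophile that has reacted (changes below 5 percentage points count as none) (no change / it rises / it falls)

- where a step has two of a species, its rate is k times that concentration squared, and two are used at each turn
- as a solid, counted per litre of solution: solid nucleophile
- at the start none of the solid nucleophile is in solution
- run time (maple): 80 min

For the trend to read anything but no change, the part of the electrophile reacted has to differ by 5 percentage points between maple and elm. Free base reaches the coupling through the acid set free: acid taken up by nucleophile removes one more nucleophile from solution, and acid taken up by free base does not. The large thing to reckon first is therefore the supply of nucleophile, and the base is a correction to it.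

Dissolving runs with coefficient 7.4 × 10⁻⁴ s⁻¹ on the gap below 0.063 M, and the coupling, with electrophile held as charged, pulls on dissolved nucleophile at 2.13 × 10⁻⁴ s⁻¹. Dissolving pays for coupling at 0.0489 M, the holding level, reached with a lag of 17.5 min; the homo dimer is ignored in this reckoning. Electrophile then falls in a pseudo-first-order way over 80 min less the lag, which gives 16.3 % reacted at one nucleophile per turn.

At two nucleophile per turn the pull doubles, the level is 0.0400 M, the lag 14.3 min, and the part reacted 14.2 %. Each turn in maple and in elm costs between those two ends, and the whole span of 2.1 points is smaller than the 5 points required. The middle of the span gives 15.2 % for maple, 15.2 % for elm, and the trend no change.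

The forecast gave 14.3 %, 14.7 % and no change, holding that “doubling the base changes conversion by well under 5 points”. The simulation gives 14.8 % for maple, 15.1 % for elm and no change, a change of 0.31 points.

In elm the nucleophile stands at 0.0434 M after 80.0 min, lower than the holding level and higher than the doubled-pull level. The neighbouring flask is elm with 0.88 M of electrophile. At one nucleophile per turn its holding level is 0.0293 M, its lag 10.5 min, and its part reacted 11.2 %. That flask ends with more salt of the base, 0.0889 M, than protonated nucleophile, 0.00645 M. Its nucleophile stands at 0.0287 M, and its part reacted is 10.8 %.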